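Late in the summer flask, from 3.00 d to 6.00 d, the product reads a flat 13.1%, with 86.9% of the starting material unreacted. Before we act at 8.0 d, we need to know what stopped it.

common to all: starting material 0.50 M

| charge | coupling partner | free catalyst | remark | time |
|---|---|---|---|---|
| summer | 0.90 M | 1.5 mM | the very flask that is asked about, followed so far |  |
| spring | 0.90 M | 1 mM | run made earlier |  |
| flask | 0.900 M | 1.5 mM |  | 8.0 d |

summer run (percent of the starting material charged)

| time / d | product / % |
|---|---|
| 0.333 | 4.6 |
| 1.04 | 11.8 |
| 1.67 | 12.5 |
| 3.00 | 13.1 |
| 4.00 | 13.2 |
| 5.00 | 12.9 |
| 6.00 | 13.0 |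

spring run (percent of the starting material charged)

| time / h | product / % |
|---|---|
| 2.50 | 0.1 |
| 8.00 | 3.9 |
| 15.0 | 6.2 |
| 20.0 | 8.0 |
| 30.0 | 7.7 |
| 40.0 | 7.4 |
| 50.0 | 9.2 |

(standard deviation of a reading: 1 percentage point)

- zeta: at 8.0 d add coupling partner, 50.0% of the amount charged, then wait 15 d
- eta: at 8.0 d add free catalyst, 100% of the amount charged, then wait 15 d
- delta: change nothing and wait 15 d more
- gamma: at 8.0 d take out 90% of the by-product then present, then wait 15 d

- additions leave the volume as it is

- product, in percent of the starting material first charged, at 8.0 d
- what to do for the largest gain in product; "none" if nothing gains more than 2 percentage points (zeta / eta / delta / gamma / none)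
- product present, in percent of the starting material first charged, after zeta
- product present, in percent of the starting material first charged, after eta

We take the run in slow motion. At the start the spring run reads 0.1% at 2.50 h. In the middle the two runs climb side by side: summer reads 4.6% at 0.333 d, spring 3.9% at 8.00 h. Towards the end summer reads 11.8% at 1.04 d and spring 8.0% at 20.0 h, and spring then levels off near 8.07%.

So with 1.50 times the catalyst the plateau reads 1.62 times as high, within a scatter of 1 percentage point, and the stop shows no sign of coming sooner. Some clock is running that the catalyst load does not visibly set.

Two clocks fit: a catalyst dying at a pace that ignores its own concentration, or a first-order loss of the coupling partner, for which the catalyst merely competes. The two runs report product and nothing else, and on these readings both clocks stand open. Our own reckoning commits to the second as the plainer clock, which makes the coupling partner the limiting reagent despite its 1.80 equivalents.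

In the summer flask:

c(product) at the plateau = 13.1% × 0.50 M = 65.2 mM

65.2 mM / 0.90 M = 7.25%

This product made per coupling partner charged, the partner yield, we freeze for a further portion of coupling partner in this same flask, at this catalyst charge. Zeta adds 0.450 M of coupling partner, so:

gain = 7.25% × 0.450 M / 0.50 M = 6.5 points

product after zeta = 19.6%

We therefore expect 13.1% at 8.0 d, the same 13.1% after eta, delta or gamma, and choose zeta.

The forecast matches our 13.1% at 8.0 d within its rounding but parts from us on the choice: 13% now, eta as best, 13% after zeta and 25% after eta, on the ground that “The catalyst has died”.

The flask gives 12.8% at 8.0 d, and zeta gains most, reaching 20.0%, while eta leaves 12.8%. At 8.00 d the coupling partner stands at 0% of its charge and free catalyst at 86.2% of the catalyst charged.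

    catalyst intermediate B → by-product + catalyst intermediate C (k = 7.28 h⁻¹)
    catalyst intermediate D → free catalyst + product (k = 62.5 h⁻¹)
    coupling partner + free catalyst ⇌ catalyst intermediate A (K = 2.34 M⁻¹, k = 30.3 M⁻¹ h⁻¹)
    2 catalyst intermediate A → spent catalyst (k = 39.9 M⁻¹ h⁻¹)
    starting material + catalyst intermediate A ⇌ catalyst intermediate B (K = 2.90 M⁻¹, k = 62.1 M⁻¹ h⁻¹)
    catalyst intermediate C → catalyst intermediate D (k = 371 h⁻¹)
    coupling partner → decomposed reagent (k = 0.0911 h⁻¹)

The partner yield reckoned a gain of 6.5 points, and zeta gave 7.1 points. For the neighbour flask charged with 2.2 M of coupling partner from the start, the same yield reckons 31.9%, but that flask gives 18.3%, with spent catalyst at 25.0% of the catalyst charged.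

The numbers in the tables come from a simulation for substances that don't exist; noise was put on by code.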